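**Plan**

- Retrosynthesis: the aldehyde is traced back to CH2OH and the phenols to benzyl ethers. The dihydrofuran is then cut at O1–C2, ring A is cut at C3a–C4, C4–C5 and C7–C7a into a chiral siloxyalkyne and a 3-(silyloxymethyl)cyclobutenone, and the C2–C3 bond is cut as an aldol.
- Enabling feature: ring A (C3a, C4, C5, C6, C7, C7a) is a resorcinol with its oxygens on C4 and C7a flanking C3a and the formyl carbon on C6 para to C3a. A 3-substituted cyclobutenone and a siloxyalkyne deliver exactly this pattern, and the two oxygens become equivalent after desilylation, so either can close the furan.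
- Forward order: both outer aryl rings are bought and joined by the aldol. The acyl carbon is homologated to the siloxyalkyne, the four-membered ring is made separately, the benzannulation builds ring A and unites the halves, and the dihydrofuran closes last.
- Stereochemistry: C3 is the α-carbon of an Evans syn aldol ((R)-4-benzyloxazolidinone, Z boron enolate) and is carried unchanged. C2 is re-set trans to C3 in the acid-mediated ring closure, giving (2S,3S).

Key step: step 12

Remark on the chemistry: benzofuran numbering of the target (O1, C2, C3, C3a, C4 to C7, C7a) is used for the atoms that become them. Ring A is locally symmetric until the furan closes, so the ketene-derived oxygen-bearing carbon is called C4 and the alkyne-derived one C7a.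

**Route**

Step 1
Reactants: 1 methyl 3,5-dihydroxyphenylacetate
Product: 2 methyl 3,5-bis(benzyloxy)phenylacetate
Conditions: BnBr, K2CO3, acetone, reflux
Reagents that add atoms: benzyl bromide, BrCc1ccccc1
Why: Williamson etherification of both phenols should proceed cleanly because K2CO3 is too weak a base to deprotonate the arylacetate methylene.

Step 2
Reactants: 2 methyl 3,5-bis(benzyloxy)phenylacetate
Product: 3 3,5-bis(benzyloxy)phenylacetic acid
Conditions: LiOH·H2O, THF/MeOH/H2O, rt; then 1 M HCl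
Reagents that add atoms: lithium hydroxide, [Li+].[OH-]
Why: Ordinary ester saponification, to which the aryl benzyl ethers are inert.

Step 3
Reactants: 3 3,5-bis(benzyloxy)phenylacetic acid; 4 (R)-4-benzyl-1,3-oxazolidin-2-one
Product: 6 (R)-4-benzyl-3-{[3,5-bis(benzyloxy)phenyl]acetyl}-1,3-oxazolidin-2-one, via mixed pivalic anhydride 5 (not isolated)
Conditions: PivCl, Et3N, THF, −20 → 0 °C; then 4, LiCl, 0 °C → rt
Reagents that add atoms: none
Why: N-acylation of the oxazolidinone by the mixed anhydride (LiCl/Et3N variant) should occur at the less hindered arylacetyl carbonyl, the pivaloyl half of 5 leaving as pivalate.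

Step 4
Reactants: 6 (R)-4-benzyl-3-{[3,5-bis(benzyloxy)phenyl]acetyl}-1,3-oxazolidin-2-one; 7 4-(benzyloxy)benzaldehyde
Product: 10 syn aldol adduct (4R)-4-benzyl-3-{(2R,3R)-2-[3,5-bis(benzyloxy)phenyl]-3-[4-(benzyloxy)phenyl]-3-hydroxypropanoyl}-1,3-oxazolidin-2-one, via Z boron enolate 8 (not isolated), via boron aldolate 9 (not isolated)
Conditions: Bu2BOTf, i-Pr2NEt, CH2Cl2, −78 → 0 °C; 7, −78 → 0 °C; then pH 7 buffer, MeOH, 30% H2O2, 0 °C
Reagents that add atoms: none
Why: Evans syn aldol in which the Z dibutylboron enolate reacts through a chair Zimmerman–Traxler transition state with the benzyl group of the (R)-auxiliary shielding one enolate face, which should set the α-carbon (future C3, R here) and the syn carbinol (R here).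

Step 5
Reactants: 10 syn aldol adduct
Product: 11 (4R)-4-benzyl-3-{(2R,3R)-2-[3,5-bis(benzyloxy)phenyl]-3-[4-(benzyloxy)phenyl]-3-(tert-butyldimethylsilyloxy)propanoyl}-1,3-oxazolidin-2-one
Conditions: TBSOTf, 2,6-lutidine, CH2Cl2, −78 → 0 °C
Reagents that add atoms: tert-butyldimethylsilyl triflate, CC(C)(C)[Si](C)(C)OS(=O)(=O)C(F)(F)F
Why: Silylation with the triflate and a hindered pyridine base is fast at low temperature and should not trigger retro-aldol cleavage of this arylacetate-derived aldol.

Step 6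
Reactants: 11 silyl-protected aldol imide
Product: 12 (2S,3R)-2-[3,5-bis(benzyloxy)phenyl]-3-[4-(benzyloxy)phenyl]-3-(tert-butyldimethylsilyloxy)propan-1-ol
Conditions: LiBH4, MeOH (1 equiv), THF, 0 °C
Reagents that add atoms: none
Why: Reductive cleavage of the imide by hydride attack at the exocyclic carbonyl should release the recoverable auxiliary and give the primary alcohol without touching the α-stereocentre.

Step 7
Reactants: 12 primary alcohol
Product: 13 (2R,3R)-2-[3,5-bis(benzyloxy)phenyl]-3-[4-(benzyloxy)phenyl]-3-(tert-butyldimethylsilyloxy)propanal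
Conditions: Dess–Martin periodinane, NaHCO3, CH2Cl2, 0 °C; used crude at once
Reagents that add atoms: none
Why: Dess–Martin oxidation under bicarbonate buffering is neutral and fast, and the aldehyde is carried on without chromatography because its α-aryl stereocentre is enolisable.

Step 8
Reactants: 13 α-aryl β-silyloxy aldehyde
Product: 14 (3R,4R)-3-[3,5-bis(benzyloxy)phenyl]-4-[4-(benzyloxy)phenyl]-1,1-dibromo-4-(tert-butyldimethylsilyloxy)but-1-ene
Conditions: CBr4, PPh3, Zn dust, CH2Cl2, rt (reagent pre-formed); then 13, 0 °C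
Reagents that add atoms: carbon tetrabromide, BrC(Br)(Br)Br
Why: Corey–Fuchs dibromomethylenation with the weakly basic ylide Ph3P=CBr2 (zinc variant, no amine) adds the future C7a carbon without enolising the aldehyde, and any C3 epimer formed would be a separable diastereomer.

Step 9
Reactants: 14 1,1-dibromoalkene
Product: 17 triisopropyl{[(3S,4R)-3-[3,5-bis(benzyloxy)phenyl]-4-[4-(benzyloxy)phenyl]-4-(tert-butyldimethylsilyloxy)but-1-yn-1-yl]oxy}silane, via lithium acetylide 15 (not isolated), via lithium ynolate 16 (not isolated)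
Conditions: n-BuLi (2.05 equiv), THF, −78 °C; LiOOt-Bu (from t-BuOOH, LiN(SiMe3)2), −78 → 0 °C; TIPSOTf, −78 → 0 °C; used promptly
Reagents that add atoms: lithium tert-butyl peroxide, CC(C)(C)OO[Li]; triisopropylsilyl triflate, CC(C)[Si](C(C)C)(C(C)C)OS(=O)(=O)C(F)(F)F
Why: The second stage of the Corey–Fuchs sequence gives the lithium acetylide, electrophilic oxygen transfer from the lithium peroxide turns it into the ynolate, and the hard silyl triflate traps it on oxygen (acetylide oxidation route to siloxyalkynes), while two equivalents of n-BuLi at −78 °C should leave the propargylic benzylic C3–H alone.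

Step 10
Reactants: 18 tert-butyldimethyl(prop-2-yn-1-yloxy)silane; 19 trichloroacetyl chloride
Product: 21 4,4-dichloro-3-[(tert-butyldimethylsilyloxy)methyl]cyclobut-2-en-1-one, via dichloroketene 20 (not isolated)
Conditions: Zn–Cu couple, Et2O/DME, rt (slow addition of 19)
Reagents that add atoms: none
Why: Ketene–alkyne (2+2) cycloaddition in which the terminal alkyne carbon bonds to the carbonyl carbon of dichloroketene generated by zinc dechlorination, which places the silyloxymethyl group on C3 of the cyclobutenone, with DME sequestering ZnCl2.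

Step 11
Reactants: 21 dichlorocyclobutenone
Product: 22 3-[(tert-butyldimethylsilyloxy)methyl]cyclobut-2-en-1-one
Conditions: Zn dust, TMEDA, AcOH, EtOH, 0 °C → rt
Reagents that add atoms: none
Why: Zinc reduction of the α,α-dichloro ketone under TMEDA/AcOH buffering should remove both chlorines without opening or isomerising the strained enone or cleaving the silyl ether.

Step 12
Reactants: 17 chiral triisopropylsiloxyalkyne; 22 silyloxymethylcyclobutenone
Product: 27 2-{(1S,2R)-1-[3,5-bis(benzyloxy)phenyl]-2-[4-(benzyloxy)phenyl]-2-(tert-butyldimethylsilyloxy)ethyl}-5-[(tert-butyldimethylsilyloxy)methyl]-3-(triisopropylsilyloxy)phenol, via vinylketene 23 (not isolated), via 4-vinylcyclobutenone 24 (not isolated), via dienylketene 25 (not isolated), via cyclohexadienone 26 (not isolated)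
Conditions: toluene, 80 °C, then 110 °C, argon; cyclobutenone in excess
Reagents that add atoms: none
Why: Heating opens 22 by reversible 4π electrocyclic cleavage to vinylketene 23, which adds to the siloxyalkyne in a (2+2) cycloaddition to give 24; a second 4π opening gives dienylketene 25, 6π electrocyclisation gives cyclohexadienone 26, and tautomerisation gives phenol 27, so that the whole cascade is an isomerising union of the two reactants in which every atom of both is retained. This is the Danheiser benzannulation in its siloxyalkyne version, the closest known reaction type being the thermal union of trialkylsiloxyalkynes with 3-substituted cyclobutenones to give 2,5-disubstituted resorcinol monosilyl ethers. Ring A is the only ring closed: the bonds C4–C3a and C7–C7a form in the (2+2) step and the ring-closing bond C4–C5 forms in the thermal disrotatory 6π electrocyclisation of 25. No stereocentre is created in the product, since the transient ring CH of 24 is erased on ring opening, and C3 is untouched because the cascade is neutral and free of acid or base. The one selectivity needed is the orientation of the ketene–alkyne (2+2): the siloxy oxygen makes the chain-bearing alkyne carbon the nucleophile toward the ketene carbonyl carbon, so OH and OTIPS flank the C3 chain, and the 3-substituent of the cyclobutenone places CH2OTBS para to it. An excess of 22 offsets vinylketene dimerisation, and the temperature is held at or below 110 °C so that the siloxyalkyne does not rearrange to a silylketene.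

Step 13
Reactants: 27 benzannulated resorcinol monosilyl ether
Product: 28 2-{(1S,2R)-1-[3,5-bis(benzyloxy)phenyl]-2-[4-(benzyloxy)phenyl]-2-hydroxyethyl}-5-(hydroxymethyl)benzene-1,3-diol
Conditions: TBAF (excess), THF, 0 °C → rt, argon; H2O work-up
Reagents that add atoms: none
Why: Fluoride-driven desilylation should cleave the aryl triisopropylsilyl ether and both tert-butyldimethylsilyl ethers, exposing the locally symmetric resorcinol and the benzylic carbinol while leaving the benzyl ethers untouched.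

Step 14
Reactants: 28 resorcinol diol
Product: 29 (2S,3S)-3-[3,5-bis(benzyloxy)phenyl]-2-[4-(benzyloxy)phenyl]-6-(hydroxymethyl)-2,3-dihydro-1-benzofuran-4-ol
Conditions: TsOH·H2O (10 mol %), MeCN/CH2Cl2 (dilute), −20 → 0 °C
Reagents that add atoms: none
Why: In this acid-catalysed cyclodehydration only the secondary carbinol ionises (para-benzyloxy-stabilised cation, whereas the CH2OH on C6 is meta to both ring-A oxygens), and 5-exo-trig capture by either equivalent phenol oxygen should place the C2 aryl trans to the C3 aryl under both kinetic and thermodynamic control, so C2 (S) follows from C3 (S), with low temperature suppressing elimination to the triarylethene.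

Step 15
Reactants: 29 dihydrobenzofuran diol
Product: 30 (2S,3S)-3-[3,5-bis(benzyloxy)phenyl]-2-[4-(benzyloxy)phenyl]-4-hydroxy-2,3-dihydro-1-benzofuran-6-carbaldehyde
Conditions: activated MnO2, EtOAc, rt
Reagents that add atoms: none
Why: MnO2 oxidises benzylic alcohols selectively to aldehydes without over-oxidation and should leave the meta-disposed phenol and the dihydrofuran alone.

Step 16
Reactants: 30 tribenzyl aldehyde
Product: 31 (2S,3S)-3-(3,5-dihydroxyphenyl)-4-hydroxy-2-(4-hydroxyphenyl)-2,3-dihydro-1-benzofuran-6-carbaldehyde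
Conditions: BCl3, C6HMe5, CH2Cl2, −78 °C; then MeOH, H2O
Reagents that add atoms: none
Why: BCl3-mediated debenzylation with pentamethylbenzene as a non-coordinating benzyl-cation scavenger cleaves aryl benzyl ethers at −78 °C without any reducing agent, so the aldehyde and the benzylic C2–O bond, both at risk under hydrogenolysis, should survive.

**Compound list**

1 | methyl 3,5-dihydroxyphenylacetate | COC(=O)Cc1cc(O)cc(O)c1 | starting material
2 | methyl 3,5-bis(benzyloxy)phenylacetate | COC(=O)Cc1cc(OCc2ccccc2)cc(OCc2ccccc2)c1 | intermediate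
3 | 3,5-bis(benzyloxy)phenylacetic acid | OC(=O)Cc1cc(OCc2ccccc2)cc(OCc2ccccc2)c1 | intermediate
4 | (R)-4-benzyl-1,3-oxazolidin-2-one | O=C1N[C@H](Cc2ccccc2)CO1 | starting material
5 | [3,5-bis(benzyloxy)phenyl]acetic pivalic anhydride | CC(C)(C)C(=O)OC(=O)Cc1cc(OCc2ccccc2)cc(OCc2ccccc2)c1 | intermediate (not isolated)
6 | (R)-4-benzyl-3-{[3,5-bis(benzyloxy)phenyl]acetyl}-1,3-oxazolidin-2-one | O=C(Cc1cc(OCc2ccccc2)cc(OCc2ccccc2)c1)N1[C@H](Cc2ccccc2)COC1=O | intermediate
7 | 4-(benzyloxy)benzaldehyde | O=Cc1ccc(OCc2ccccc2)cc1 | starting material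
8 | Z dibutylboron enolate of 6 (O–B cis to the aryl group) | CCCCB(CCCC)O/C(=C\c1cc(OCc2ccccc2)cc(OCc2ccccc2)c1)N1[C@H](Cc2ccccc2)COC1=O | intermediate (not isolated)
9 | O-dibutylboryl aldolate of 10 | CCCCB(CCCC)O[C@@H](c1ccc(OCc2ccccc2)cc1)[C@H](C(=O)N1[C@H](Cc2ccccc2)COC1=O)c1cc(OCc2ccccc2)cc(OCc2ccccc2)c1 | intermediate (not isolated)
10 | (4R)-4-benzyl-3-{(2R,3R)-2-[3,5-bis(benzyloxy)phenyl]-3-[4-(benzyloxy)phenyl]-3-hydroxypropanoyl}-1,3-oxazolidin-2-one | O[C@@H](c1ccc(OCc2ccccc2)cc1)[C@H](C(=O)N1[C@H](Cc2ccccc2)COC1=O)c1cc(OCc2ccccc2)cc(OCc2ccccc2)c1 | intermediate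
11 | (4R)-4-benzyl-3-{(2R,3R)-2-[3,5-bis(benzyloxy)phenyl]-3-[4-(benzyloxy)phenyl]-3-(tert-butyldimethylsilyloxy)propanoyl}-1,3-oxazolidin-2-one | CC(C)(C)[Si](C)(C)O[C@@H](c1ccc(OCc2ccccc2)cc1)[C@H](C(=O)N1[C@H](Cc2ccccc2)COC1=O)c1cc(OCc2ccccc2)cc(OCc2ccccc2)c1 | intermediate
12 | (2S,3R)-2-[3,5-bis(benzyloxy)phenyl]-3-[4-(benzyloxy)phenyl]-3-(tert-butyldimethylsilyloxy)propan-1-ol | CC(C)(C)[Si](C)(C)O[C@@H](c1ccc(OCc2ccccc2)cc1)[C@H](CO)c1cc(OCc2ccccc2)cc(OCc2ccccc2)c1 | intermediate
13 | (2R,3R)-2-[3,5-bis(benzyloxy)phenyl]-3-[4-(benzyloxy)phenyl]-3-(tert-butyldimethylsilyloxy)propanal | CC(C)(C)[Si](C)(C)O[C@@H](c1ccc(OCc2ccccc2)cc1)[C@H](C=O)c1cc(OCc2ccccc2)cc(OCc2ccccc2)c1 | intermediate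
14 | (3R,4R)-3-[3,5-bis(benzyloxy)phenyl]-4-[4-(benzyloxy)phenyl]-1,1-dibromo-4-(tert-butyldimethylsilyloxy)but-1-ene | CC(C)(C)[Si](C)(C)O[C@@H](c1ccc(OCc2ccccc2)cc1)[C@H](C=C(Br)Br)c1cc(OCc2ccccc2)cc(OCc2ccccc2)c1 | intermediate
15 | lithium acetylide of the terminal alkyne derived from 14 (configuration unchanged) | CC(C)(C)[Si](C)(C)O[C@@H](c1ccc(OCc2ccccc2)cc1)[C@H](C#C[Li])c1cc(OCc2ccccc2)cc(OCc2ccccc2)c1 | intermediate (not isolated)
16 | lithium ynolate corresponding to 17 (OLi in place of OSi) | CC(C)(C)[Si](C)(C)O[C@@H](c1ccc(OCc2ccccc2)cc1)[C@H](C#CO[Li])c1cc(OCc2ccccc2)cc(OCc2ccccc2)c1 | intermediate (not isolated)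
17 | triisopropyl{[(3S,4R)-3-[3,5-bis(benzyloxy)phenyl]-4-[4-(benzyloxy)phenyl]-4-(tert-butyldimethylsilyloxy)but-1-yn-1-yl]oxy}silane | CC(C)(C)[Si](C)(C)O[C@@H](c1ccc(OCc2ccccc2)cc1)[C@H](C#CO[Si](C(C)C)(C(C)C)C(C)C)c1cc(OCc2ccccc2)cc(OCc2ccccc2)c1 | intermediate
18 | tert-butyldimethyl(prop-2-yn-1-yloxy)silane | C#CCO[Si](C)(C)C(C)(C)C | starting material
19 | trichloroacetyl chloride | O=C(Cl)C(Cl)(Cl)Cl | starting material
20 | dichloroketene | O=C=C(Cl)Cl | intermediate (not isolated)
21 | 4,4-dichloro-3-[(tert-butyldimethylsilyloxy)methyl]cyclobut-2-en-1-one | O=C1C=C(CO[Si](C)(C)C(C)(C)C)C1(Cl)Cl | intermediate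
22 | 3-[(tert-butyldimethylsilyloxy)methyl]cyclobut-2-en-1-one | O=C1C=C(CO[Si](C)(C)C(C)(C)C)C1 | intermediate
23 | vinylketene 3-[(tert-butyldimethylsilyloxy)methyl]buta-1,3-dien-1-one | O=C=CC(=C)CO[Si](C)(C)C(C)(C)C | intermediate (not isolated)
24 | 2-{(1S,2R)-1-[3,5-bis(benzyloxy)phenyl]-2-[4-(benzyloxy)phenyl]-2-(tert-butyldimethylsilyloxy)ethyl}-4-[3-(tert-butyldimethylsilyloxy)prop-1-en-2-yl]-3-(triisopropylsilyloxy)cyclobut-2-en-1-one (both epimers at ring C4) | CC(C)(C)[Si](C)(C)O[C@@H](c1ccc(OCc2ccccc2)cc1)[C@H](C1=C(O[Si](C(C)C)(C(C)C)C(C)C)C(C(=C)CO[Si](C)(C)C(C)(C)C)C1=O)c1cc(OCc2ccccc2)cc(OCc2ccccc2)c1 | intermediate (not isolated)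
25 | dienylketene (3E)-2-{(1S,2R)-1-[3,5-bis(benzyloxy)phenyl]-2-[4-(benzyloxy)phenyl]-2-(tert-butyldimethylsilyloxy)ethyl}-5-[(tert-butyldimethylsilyloxy)methyl]-3-(triisopropylsilyloxy)hexa-1,3,5-trien-1-one | CC(C)(C)[Si](C)(C)O[C@@H](c1ccc(OCc2ccccc2)cc1)[C@H](C(=C=O)/C(O[Si](C(C)C)(C(C)C)C(C)C)=C\C(=C)CO[Si](C)(C)C(C)(C)C)c1cc(OCc2ccccc2)cc(OCc2ccccc2)c1 | intermediate (not isolated)
26 | 2-{(1S,2R)-1-[3,5-bis(benzyloxy)phenyl]-2-[4-(benzyloxy)phenyl]-2-(tert-butyldimethylsilyloxy)ethyl}-5-[(tert-butyldimethylsilyloxy)methyl]-3-(triisopropylsilyloxy)cyclohexa-2,4-dien-1-one | CC(C)(C)[Si](C)(C)O[C@@H](c1ccc(OCc2ccccc2)cc1)[C@H](C1=C(O[Si](C(C)C)(C(C)C)C(C)C)C=C(CO[Si](C)(C)C(C)(C)C)CC1=O)c1cc(OCc2ccccc2)cc(OCc2ccccc2)c1 | intermediate (not isolated)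
27 | 2-{(1S,2R)-1-[3,5-bis(benzyloxy)phenyl]-2-[4-(benzyloxy)phenyl]-2-(tert-butyldimethylsilyloxy)ethyl}-5-[(tert-butyldimethylsilyloxy)methyl]-3-(triisopropylsilyloxy)phenol | CC(C)(C)[Si](C)(C)O[C@@H](c1ccc(OCc2ccccc2)cc1)[C@H](c1c(O)cc(CO[Si](C)(C)C(C)(C)C)cc1O[Si](C(C)C)(C(C)C)C(C)C)c1cc(OCc2ccccc2)cc(OCc2ccccc2)c1 | intermediate
28 | 2-{(1S,2R)-1-[3,5-bis(benzyloxy)phenyl]-2-[4-(benzyloxy)phenyl]-2-hydroxyethyl}-5-(hydroxymethyl)benzene-1,3-diol | O[C@@H](c1ccc(OCc2ccccc2)cc1)[C@H](c1c(O)cc(CO)cc1O)c1cc(OCc2ccccc2)cc(OCc2ccccc2)c1 | intermediate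
29 | (2S,3S)-3-[3,5-bis(benzyloxy)phenyl]-2-[4-(benzyloxy)phenyl]-6-(hydroxymethyl)-2,3-dihydro-1-benzofuran-4-ol (2,3-trans) | OCc1cc(O)c2c(c1)O[C@H](c1ccc(OCc3ccccc3)cc1)[C@H]2c1cc(OCc3ccccc3)cc(OCc3ccccc3)c1 | intermediate
30 | (2S,3S)-3-[3,5-bis(benzyloxy)phenyl]-2-[4-(benzyloxy)phenyl]-4-hydroxy-2,3-dihydro-1-benzofuran-6-carbaldehyde | O=Cc1cc(O)c2c(c1)O[C@H](c1ccc(OCc3ccccc3)cc1)[C@H]2c1cc(OCc3ccccc3)cc(OCc3ccccc3)c1 | intermediate
31 | (2S,3S)-3-(3,5-dihydroxyphenyl)-4-hydroxy-2-(4-hydroxyphenyl)-2,3-dihydro-1-benzofuran-6-carbaldehyde | O=Cc1cc(O)c2c(c1)O[C@H](c1ccc(O)cc1)[C@H]2c1cc(O)cc(O)c1 | target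

**Step count**

Total step count: 16 steps.
Longest linear sequence: 14 steps (steps 1 to 9 and 12 to 16, from 1 to 31); the cyclobutenone arm (steps 10 and 11) joins at step 12.

**Steps most likely to fail**

Step 12 (key step). The hindered, α-branched siloxyalkyne may capture the vinylketene more slowly than the ketene dimerises. At the temperature needed to open the cyclobutenone, the siloxyalkyne may also undergo a 1,3-silyl shift to a silylketene. The fallback sets out from 17 and comes back at 27. It generates the same vinylketene 23 at room temperature by photochemical Wolff rearrangement of a diazo ketone instead of by thermal opening of 22. Baylis–Hillman reaction of methyl vinyl ketone with aqueous formaldehyde (DABCO) would give 3-(hydroxymethyl)but-3-en-2-one F1. Silylation (TBSCl, imidazole, CH2Cl2) would give 3-[(tert-butyldimethylsilyloxy)methyl]but-3-en-2-one F2. Its lithium enolate (LiN(SiMe3)2, THF, −78 °C) would be acylated with CF3CO2CH2CF3 to 5-[(tert-butyldimethylsilyloxy)methyl]-1,1,1-trifluorohex-5-ene-2,4-dione F3. Detrifluoroacetylative diazo transfer (MsN3, Et3N, H2O, MeCN) would then give 1-diazo-3-[(tert-butyldimethylsilyloxy)methyl]but-3-en-2-one F4. Irradiation of F4 in the presence of 17 (300 nm, CH2Cl2, rt) would expel dinitrogen and deliver 23, whose (2+2) addition to 17 can then run at ambient temperature. Brief warming (toluene, 80 °C) would take 24 through 25 and 26 to 27.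

Step 9. Oxygen transfer from the peroxide to the congested lithium acetylide may stall. Any surplus base may also metalate the doubly activated propargylic benzylic C3–H, leading to epimerisation, allene formation or loss of silanolate. The fallback sets out from 11 and comes back at 17. It is a Kowalski ester homologation, which reaches ynolate 16 by a carbenoid 1,2-shift instead of by acetylide oxidation and bypasses the aldehyde altogether. Peroxide-assisted hydrolysis of 11 (LiOH, H2O2, THF/H2O, 0 °C) would give (2R,3R)-2-[3,5-bis(benzyloxy)phenyl]-3-[4-(benzyloxy)phenyl]-3-(tert-butyldimethylsilyloxy)propanoic acid F5. Methylation (Me3SiCHN2, MeOH/toluene) would give its methyl ester F6. Addition of LiCHBr2 (CH2Br2, lithium 2,2,6,6-tetramethylpiperidide, THF, −78 °C) followed by LiN(SiMe3)2 would give the lithium enolate of (3R,4R)-3-[3,5-bis(benzyloxy)phenyl]-4-[4-(benzyloxy)phenyl]-1,1-dibromo-4-(tert-butyldimethylsilyloxy)butan-2-one F7. Bromine–lithium exchange with n-BuLi and warming would make the C3 carbon migrate with retention to give 16, and TIPSOTf would then give 17. The strongly basic first stage can enolise F6, which is why this route is held in reserve.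

Step 16. BCl3 may ionise the C2–O bond of the 2-(4-oxyphenyl)dihydrofuran, causing ring opening, C2 epimerisation or Friedel–Crafts alkylation. Complexation of the Lewis acid by the aldehyde and the phenoxides may also leave benzyl ethers uncleaved. The fallback sets out from 29 and comes back at 31. It reverses the order of the last two operations and makes the deprotection reductive while no aldehyde is present. Hydrogenolysis of 29 (H2, 1 atm, Pd/C, EtOAc/MeOH, rt, stopped at complete debenzylation) would give (2S,3S)-3-(3,5-dihydroxyphenyl)-6-(hydroxymethyl)-2-(4-hydroxyphenyl)-2,3-dihydro-1-benzofuran-4-ol F8. Chemoselective oxidation of its benzylic alcohol (activated MnO2, acetone, rt) would then give 31.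

Further compounds
F1 | step 12 | 3-(hydroxymethyl)but-3-en-2-one | CC(=O)C(=C)CO
F2 | step 12 | 3-[(tert-butyldimethylsilyloxy)methyl]but-3-en-2-one | CC(=O)C(=C)CO[Si](C)(C)C(C)(C)C
F3 | step 12 | 5-[(tert-butyldimethylsilyloxy)methyl]-1,1,1-trifluorohex-5-ene-2,4-dione | O=C(CC(=O)C(=C)CO[Si](C)(C)C(C)(C)C)C(F)(F)F
F4 | step 12 | 1-diazo-3-[(tert-butyldimethylsilyloxy)methyl]but-3-en-2-one | [N-]=[N+]=CC(=O)C(=C)CO[Si](C)(C)C(C)(C)C
F5 | step 9 | (2R,3R)-2-[3,5-bis(benzyloxy)phenyl]-3-[4-(benzyloxy)phenyl]-3-(tert-butyldimethylsilyloxy)propanoic acid | CC(C)(C)[Si](C)(C)O[C@@H](c1ccc(OCc2ccccc2)cc1)[C@H](C(=O)O)c1cc(OCc2ccccc2)cc(OCc2ccccc2)c1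
F6 | step 9 | methyl (2R,3R)-2-[3,5-bis(benzyloxy)phenyl]-3-[4-(benzyloxy)phenyl]-3-(tert-butyldimethylsilyloxy)propanoate | CC(C)(C)[Si](C)(C)O[C@@H](c1ccc(OCc2ccccc2)cc1)[C@H](C(=O)OC)c1cc(OCc2ccccc2)cc(OCc2ccccc2)c1
F7 | step 9 | (3R,4R)-3-[3,5-bis(benzyloxy)phenyl]-4-[4-(benzyloxy)phenyl]-1,1-dibromo-4-(tert-butyldimethylsilyloxy)butan-2-one | CC(C)(C)[Si](C)(C)O[C@@H](c1ccc(OCc2ccccc2)cc1)[C@H](C(=O)C(Br)Br)c1cc(OCc2ccccc2)cc(OCc2ccccc2)c1
F8 | step 16 | (2S,3S)-3-(3,5-dihydroxyphenyl)-6-(hydroxymethyl)-2-(4-hydroxyphenyl)-2,3-dihydro-1-benzofuran-4-ol | OCc1cc(O)c2c(c1)O[C@H](c1ccc(O)cc1)[C@H]2c1cc(O)cc(O)c1
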